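The numbers in the tables stem from a simulated flask for substances that don't exist, noise included.

The pitfall in this flask is to take the Q reading for free Q. E turns into Q, E and Q join to Z, and five charges stand for 6.0 min.

| flask | E | remark | time |
|---|---|---|---|
| green | 0.63 mM | run made earlier |  |
| teal | 41 mM | run made earlier |  |
| alpha | 0.80 mM |  | 6.0 min |
| gamma | 2.0 mM |  | 6.0 min |
| epsilon | 6.0 mM |  | 6.0 min |
| zeta | 20 mM |  | 6.0 min |
| theta | 60 mM |  | 6.0 min |

| run | time / min | Q / % | E / % |
|---|---|---|---|
| green | 0.250 | 26.4 | 73.1 |
| green | 0.833 | 45.7 | 51.4 |
| green | 1.33 | 51.0 | 47.9 |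
| green | 2.50 | 51.6 | 46.5 |
| green | 3.00 | 51.3 | 49.0 |
| green | 4.00 | 51.9 | 46.2 |
| teal | 0.250 | 27.0 | 60.8 |
| teal | 0.833 | 48.9 | 35.6 |
| teal | 1.33 | 50.0 | 34.2 |
| teal | 2.50 | 53.3 | 32.1 |
| teal | 3.00 | 51.4 | 33.1 |
| teal | 4.00 | 51.6 | 31.6 |

(each reading ± 1 percentage point)

- percentages count the E that a species holds: one Z counts as two
- Q is meant together with its Z
- candidate steps: E <-> Q; E + Q <-> Z
- in an amount of Q, one Z counts as one Q
- the concentration of Q that is asked is that of its free form alone
- "hardly changes" means that all values lie within two and a half points (for a concentration: within two and a half percent of the largest)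

- [Q] (only what is free in solution) at the end for alpha, gamma, epsilon, zeta, theta, in this order
- how that number moves from the first to the last of them (falls, then rises / rises all the way / falls all the way / hardly changes / rises, then falls)

From 1.33 min on, both runs show no trend beyond the scatter, and 6.0 min lies later, so the asked flasks are reckoned at equilibrium, under thermodynamic control. Averaged over that plateau, green and teal read nearly the same Q, 51.5% and 51.6%, yet E reads 47.4% and 32.8%.

These numbers go together. Each Z holds one E and one Q, and the Q reading counts it once, so the shortfall of E and Q below the charge is Z counted once, 15.7% in teal. That leaves teal's readings a free pool F = [E] + [Q] of 68.6% of the charge, with [Q]/[E] read at 1.10. Read so, free Q is 0.523 of F, near half, and Z draws E and Q one for one, so from green to teal the Q reading stays close to that share while the E reading falls.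

[Z] goes with [E][Q], and [E] and [Q] keep a fixed ratio, so the charge equals F + F·F/C. Teal's readings give 61.6 mM; this C, the free pool at which Z holds as much of the charge as the pool itself, gives the apparent order of [Q] in the charge: (1 + u)/(1 + 2u), with u = F/C. For gamma the pool is reckoned at 1.94 mM, so the reckoned order is 0.970. For theta the pool is reckoned at 37.4 mM, so the reckoned order is 0.726, and the reckoned [Q] is 19.5 mM.

The forecast, slightly lower at theta than this reckoning, gave 0.41 mM, 1.01 mM, 2.87 mM, 8.3 mM and 19.4 mM, rises all the way: "Free Q always rises, though less than proportionally". The flask gives 0.414 mM, 1.02 mM, 2.89 mM, 8.35 mM and 19.7 mM, rises all the way.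

    E ⇌ Q (K = 1.10, k = 1.55 /min)
    E + Q ⇌ Z, settled at all times (K = 32.0 /M)

In alpha, E and free Q relaxed by the step E <-> Q alone, both ways together, with a half-life of 0.234 min, shorter than the 6.0 min of the run, and the making of Q from E had 97% of its turnover up to the end behind it at 1.20 min, with Z in step throughout. At the end, gamma's pool stood at 0.0315 of C with a local order of 0.97, while theta's Z held 37.5% of the charge and its pool stood at 0.609 of C.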